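Assumption: compounds 1, 3, 4 and 9 are purchased. Compound 4 is the commercial L-series glyceraldehyde acetonide, made from L-gulono-1,4-lactone or vitamin C. Prostanoid numbering (C1 = ester carbon, C20 = chain end) is used for atom labels.

## Retrosynthetic overview
- The C7 acetate and the C10 iodide go on last, by acetylation and enone α-iodination. This leads back to a diol-cyclopentenone.
- The cyclopentenone, the only ring in the target, is closed at C8–C12. The closure is a cathodic two-electron ring contraction of a 6,8-dioxabicyclo[3.2.1]oct-3-en-2-one.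
- The α-chain comes from a Z-Wittig reaction on the C6 aldehyde of that bicycle. The bicycle masks C7–O, C8–O and the C12 carbonyl and has no enolisable position.
- The bicycle comes from singlet-oxygen oxidation (photo-Achmatowicz) and ketalisation of a 2,5-disubstituted furyl carbinol.
- The carbinol comes from furan, (S)-glyceraldehyde acetonide (the source of C7) and (Z)-octenyl bromide. Ring order: furan (bought), then the pyranone/dioxolane bicycle, then the cyclopentenone.

## Route

**Step 1**
Reactants: 1 (Z)-oct-2-en-1-ol
Product: 2 (Z)-1-bromooct-2-ene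
Conditions: PBr3 (0.4 equiv), cat. pyridine, Et2O, −10 °C
Reagents that add atoms: phosphorus tribromide, BrP(Br)Br
Why: SN2 bromination of a primary allylic alcohol through its phosphite ester keeps the Z-alkene at low temperature and creates no stereocentre.

**Step 2**
Reactants: 3 furan; 4 (S)-2,2-dimethyl-1,3-dioxolane-4-carbaldehyde
Product: 5 (S)-[(S)-2,2-dimethyl-1,3-dioxolan-4-yl](furan-2-yl)methanol (anti adduct)
Conditions: 3, n-BuLi, THF, 0 °C; ZnBr2; then 4, −78 → 0 °C
Reagents that add atoms: none
Why: Felkin–Anh 1,2-addition of the 2-furyl organometallic to the α-alkoxy aldehyde gives mainly the anti carbinol, where the dioxolane CH is the purchased C7 centre and the new carbinol centre (future C8) is temporary and is erased in Step 7.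

**Step 3**
Reactants: 5; 2
Product: 6 (S)-[(S)-2,2-dimethyl-1,3-dioxolan-4-yl]{5-[(Z)-oct-2-en-1-yl]furan-2-yl}methanol
Conditions: n-BuLi (2.1 equiv), THF, −78 → 0 °C; then 2 (1.05 equiv), −78 °C → rt
Reagents that add atoms: none
Why: α-Lithiation of the furan (alkoxide/C5 dianion) followed by SN2 alkylation with the primary allylic bromide is done in this order so that no furan already carrying the acidic furfuryl/allylic CH2 has to be lithiated.

**Step 4**
Reactants: 6
Product: 7 (1S,5S,7S)-7-(hydroxymethyl)-5-[(Z)-oct-2-en-1-yl]-6,8-dioxabicyclo[3.2.1]oct-3-en-2-one (bicycle C1 = C8, C2 = C9, C5 = C12, C7 = C7; CH2OH arm endo)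
Conditions: O2, rose bengal (1 mol%), green LEDs, MeOH, −20 °C; Me2S; then p-TsOH·H2O (10 mol%), wet MeCN, rt (telescoped)
Reagents that add atoms: dioxygen, O=O (one O atom retained)
Why: This is a photo-Achmatowicz/bicycloketalisation in which 1O2 adds [4+2] to the dialkylfuran far faster than it undergoes the ene reaction with a Z-disubstituted alkene, Me2S reduction gives the (Z)-enedione that closes to the pyranone hemiketal through O8, and acid removes the acetonide so that O7 closes the favoured five-membered ketal ring, with the C12 ketal configuration fixed by the bridge geometry from C8.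

**Step 5**
Reactants: 7
Product: 8 (1S,5S,7R)-5-[(Z)-oct-2-en-1-yl]-2-oxo-6,8-dioxabicyclo[3.2.1]oct-3-ene-7-carbaldehyde
Conditions: Dess–Martin periodinane, NaHCO3, CH2Cl2, 0 °C
Reagents that add atoms: none
Why: Buffered Dess–Martin oxidation of the only free (primary) alcohol leaves the ketal, enone and alkene untouched, and the change of descriptor at C7 reflects CIP priority only.

**Step 6**
Reactants: 8; 9 (4-carboxybutyl)triphenylphosphonium bromide
Product: 10 methyl (Z)-6-{(1S,5S,7S)-5-[(Z)-oct-2-en-1-yl]-2-oxo-6,8-dioxabicyclo[3.2.1]oct-3-en-7-yl}hex-5-enoate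
Conditions: 9 (1.3 equiv), NaHMDS (2.6 equiv), THF, 0 → −78 °C; add 8, −78 → −20 °C; then MeI, DMF, rt (one pot)
Reagents that add atoms: iodomethane, CI
Why: A Z-selective Wittig olefination with the non-stabilised ylide reacts at the aldehyde well before the ketone, the bicycle tolerates the base because C8–H is a bridgehead (Bredt-protected) and C13–H2 sits next to a ketal rather than a ketone, and the carboxylate is methylated in situ.

**Step 7**
Reactants: 10
Product: 11 methyl (5Z,7S)-7-hydroxy-7-{(1R,5R)-5-hydroxy-5-[(Z)-oct-2-en-1-yl]-2-oxocyclopent-3-en-1-yl}hept-5-enoate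
Conditions: undivided cell, Mg anode / glassy-carbon cathode, n-Bu4NBF4 (0.1 M), Mg(OTf)2 (1 equiv), DMF–THF, −20 °C, 5 mA cm⁻², stop at 2.1 F mol⁻¹; AcOH then pH 7 buffer quench at −20 °C
Reagents that add atoms: none
Why: Proposed new method: cathodic two-electron (ECE) reductive ring contraction of an Achmatowicz-type bridged ketal-enone, in which the enone radical anion expels an alkoxide from a C–O bond lying about 60° out of the enone plane (either α-C8–O8 directly, or γ-C12–O7 followed by oxa-6π opening of the 2H-pyran-3-olate, both converging on the same species), the second electron gives the C8 enolate regiospecifically while the released hemiketal alkoxide unmasks the C12 ketone only at that moment so the acidic C13–H2 never meets base beforehand, and Mg2+ binds O7, O9 and O12 so that the (Z)-enolate attacks C12 through a closed bicyclo[3.2.1]-like aldol transition state on the face anti to the C6 vinyl arm (Fráter–Seebach-type induction from the purchased C7, giving 8R) with O12 held syn to the C7 arm (OH cis to the α-chain, octenyl trans), the old C8 and C12 configurations being erased; the closest known reactions are SmI2 or cathodic cleavage of α-alkoxy/α-acyloxy ketones to enolates, sacrificial-anode electro-Reformatsky aldols, and base-induced closure of (Z)-ene-1,4-diones to 4-hydroxycyclopentenones.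

**Step 8**
Reactants: 11
Product: 12 methyl (5Z,7S)-7-hydroxy-7-{(1R,5S)-5-hydroxy-3-iodo-5-[(Z)-oct-2-en-1-yl]-2-oxocyclopent-3-en-1-yl}hept-5-enoate
Conditions: I2 (1.5 equiv), pyridine–CH2Cl2 1:1, 0 °C → rt, dark; Na2S2O3 work-up
Reagents that add atoms: iodine, II
Why: Johnson α-iodination (pyridine conjugate addition, enolate iodination, elimination) works on 4,4-disubstituted cyclopentenones and is run before acetylation so that no β-acetoxy ketone sits in base, with the change of descriptor at C12 reflecting CIP priority only.

**Step 9**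
Reactants: 12
Product: 13 7-acetoxy-7,8-dihydroiodovulone I, methyl (5Z,7S)-7-acetoxy-7-{(1R,5S)-5-hydroxy-3-iodo-5-[(Z)-oct-2-en-1-yl]-2-oxocyclopent-3-en-1-yl}hept-5-enoate
Conditions: Ac2O (1.5 equiv), pyridine, CH2Cl2, 0 °C, short reaction time
Reagents that add atoms: acetic anhydride, CC(=O)OC(C)=O
Why: Acetylation is chemoselective for the secondary allylic C7–OH over the tertiary C12–OH, and the cold, DMAP-free conditions avoid E1cB loss of acetate and touch no stereocentre.

## Compound list
1 | (Z)-oct-2-en-1-ol | CCCCC/C=C\CO | starting material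
2 | (Z)-1-bromooct-2-ene | CCCCC/C=C\CBr | intermediate
3 | furan | c1ccoc1 | starting material
4 | (S)-2,2-dimethyl-1,3-dioxolane-4-carbaldehyde | CC1(C)OC[C@H](O1)C=O | starting material
5 | (S)-[(S)-2,2-dimethyl-1,3-dioxolan-4-yl](furan-2-yl)methanol | CC1(C)OC[C@H](O1)[C@H](O)c1ccco1 | intermediate
6 | (S)-[(S)-2,2-dimethyl-1,3-dioxolan-4-yl]{5-[(Z)-oct-2-enyl]furan-2-yl}methanol | CC1(C)OC[C@H](O1)[C@H](O)c1ccc(C/C=C\CCCCC)o1 | intermediate
7 | (1S,5S,7S)-7-(hydroxymethyl)-5-[(Z)-oct-2-enyl]-6,8-dioxabicyclo[3.2.1]oct-3-en-2-one | O=C1C=C[C@@]2(C/C=C\CCCCC)O[C@@H](CO)[C@@H]1O2 | intermediate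
8 | (1S,5S,7R)-5-[(Z)-oct-2-enyl]-2-oxo-6,8-dioxabicyclo[3.2.1]oct-3-ene-7-carbaldehyde | O=C1C=C[C@@]2(C/C=C\CCCCC)O[C@@H](C=O)[C@@H]1O2 | intermediate
9 | (4-carboxybutyl)triphenylphosphonium bromide | OC(=O)CCCC[P+](c1ccccc1)(c1ccccc1)c1ccccc1.[Br-] | starting material
10 | methyl (Z)-6-{(1S,5S,7S)-5-[(Z)-oct-2-enyl]-2-oxo-6,8-dioxabicyclo[3.2.1]oct-3-en-7-yl}hex-5-enoate | O=C1C=C[C@@]2(C/C=C\CCCCC)O[C@@H](/C=C\CCCC(=O)OC)[C@@H]1O2 | intermediate
11 | methyl (5Z,7S)-7-hydroxy-7-{(1R,5R)-5-hydroxy-5-[(Z)-oct-2-enyl]-2-oxocyclopent-3-en-1-yl}hept-5-enoate | CCCCC/C=C\C[C@@]1(O)C=CC(=O)[C@@H]1[C@H](/C=C\CCCC(=O)OC)O | intermediate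
12 | methyl (5Z,7S)-7-hydroxy-7-{(1R,5S)-5-hydroxy-3-iodo-5-[(Z)-oct-2-enyl]-2-oxocyclopent-3-en-1-yl}hept-5-enoate | CCCCC/C=C\C[C@@]1(O)C=C(I)C(=O)[C@@H]1[C@H](/C=C\CCCC(=O)OC)O | intermediate
13 | 7-acetoxy-7,8-dihydroiodovulone I | CCCCC/C=C\C[C@@]1(O)C=C(I)C(=O)[C@@H]1[C@H](/C=C\CCCC(=O)OC)OC(C)=O | target

## Step count
- Total steps: 9
- Longest linear sequence: 8 (Steps 2–9 from furan and 4, or equally Steps 1 and 3–9 from 1)

## Steps most likely to fail

**1. Step 7 (proposed new electroreductive ring contraction).**
- Risks:
  - unproductive γ-C12–O8 scission;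
  - proton transfer from C13–H2 to the enolate, leading to the wrong closure or alkene migration;
  - the enolate forming with E rather than Z geometry, which would erode the C8/C12 selectivity;
  - over-reduction of the product enone;
  - modest diastereoselectivity.

**2. Step 4 (photo-oxygenation and bicycloketalisation).**
- Risks:
  - acid-induced loss of C13–H from the C12 oxocarbenium, moving the skipped Z-alkene into conjugation;
  - competing [3.3.1] ketal formation through the primary OH.
- Fallback: carry the ω-chain as the alkyne by alkylating with commercial 1-bromo-2-octyne in Step 3, and reveal the Z-alkene by Lindlar semihydrogenation of the alkyne analogue of 11 before iodination. If the [3.3.1] ketal persists, temporarily silylate the primary OH so that only O7 can close.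

**3. Step 6 (Wittig on the enone-aldehyde).**
- Risks:
  - epimerisation or β-alkoxide elimination at C7;
  - ylide attack on the enone;
  - eroded Z-selectivity on the endo aldehyde.
- Fallback: two-stage C–C construction. Stork–Zhao olefination (Ph3P=CHI) gives the (Z)-vinyl iodide, then a Pd-catalysed Negishi sp2–sp3 coupling with the zinc reagent from methyl 4-iodobutanoate proceeds with retention of alkene geometry under essentially non-basic conditions.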